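The data are simulated with constants of no real substance, and the scatter is random.

The highest target reading of the cedar run, 11.0% at 1.33 min, was my first answer to when this flask peaks, since the cedar run is this same flask, followed so far.

the same everywhere: starting material 0.52 M (fed, over 10 s); precatalyst 2 mol%

| charge | coupling partner | remark | time |
|---|---|---|---|
| cedar | 0.60 equiv | the very flask that is asked about, followed so far; the fed solution adds 0.25 times the starting volume |  |
| flask | 0.600 equiv | the fed solution adds 0.25 times the starting volume | 15 min |

cedar run (percent of the starting material charged)

| time / min | target / % | starting material / % |
|---|---|---|
| 0.200 | 3.4 | 96.2 |
| 0.417 | 7.8 | 87.5 |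
| 0.667 | 10.1 | 81.2 |
| 1.33 | 11.0 | 70.6 |
| 2.50 | 9.7 | 63.7 |
| 5.00 | 9.3 | 59.8 |

(each reading ± 0.5 percentage points)

- in percentages every species weighs as the starting material in it: one side product counts as two
- charges are per starting volume, the dose included; the dosed solution carries all of it
- on the list of suspects stand: starting material + target -> side product; target <-> isomer of the product; coupling partner + precatalyst -> catalyst + spent reagent; starting material + coupling partner + catalyst <-> target + catalyst

* time, not beyond 15 min, at which the flask holds most target
* the amount of target, in percent of the starting material charged, at that time
* earliest time at which at least nineteen twentieths of that best amount are there, in min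
* latest time at which they still are, in min

That reading was one way to the peak time. For the second I looked for the crossing at which control changes hands. The net gain of target is what coupling makes minus what is drained away, and the peak stands where that difference reaches zero. So I took the slope of target over two slices, as a fraction of the charge, and carried it on from the slice midpoints to zero:

from 0.417 min to 0.667 min: 0.0920 min⁻¹

from 0.667 min to 1.33 min: 0.0136 min⁻¹

crossing: 1.08 min

The two ways parted, 1.08 min against 1.33 min, and I judged that the highest reading was the one that cheated. It can stand only on a sampled time, and it beat its neighbour by 0.9 percentage points while each reading scatters by 0.5 points. I therefore took the crossing for the time. The height I kept as read, since the slope was already small by then.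

Among the suspects, each coupling event spends one partner, and the step to isomer is first order in target. So I took the height at the crossing, where making equals draining, to go with the partner charge. Dividing the height by that charge gives 18.3% of target per equivalent of partner, and this peak per equivalent is the quantity I carried.

The forecast gave 11.3% at 1.05 min, with the window from 0.77 min to 1.5 min, and read the curve thus: “Target climbs fast, peaks near 1 min at about 11%, then relaxes to about 9.5%.”

    starting material + target → side product (k = 0.00480 L mol⁻¹ s⁻¹)
    target ⇌ isomer of the product (K = 2.70, k = 0.0360 s⁻¹)
    coupling partner + precatalyst → catalyst + spent reagent (k = 0.220 L mol⁻¹ s⁻¹)
    starting material + coupling partner + catalyst ⇌ target + catalyst, rate k4*[starting material]*[coupling partner]*[catalyst] forward; the back reaction follows from the equilibrium constant (K = 1.70 L mol⁻¹, k = 7.40 L² mol⁻² s⁻¹)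

The flask peaked at 11.1% at 0.872 min, earlier than the forecast's time, and stayed within the asked margin of that from 0.617 min to 1.37 min. The step to isomer, both ways, is part of what brings the peak so early: without it the same flask peaks at 1.40 min. It is also part of what holds the peak down, since without it the same flask reaches 19.3%. Peak per equivalent gives 11.0% for this flask. For the neighbour with 0.240 equiv of partner it gives 4.39%, and that flask reached 4.31%. For the neighbour with 1.50 equiv it gives 27.5%, and that flask reached 24.5%.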